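**Plan**

- Retrosynthesis: remove the C13 acetate and the C8 methacrylate. Return the C5=C6 enol lactone (ring C) to a furan built from C6, C7, C11 and C12. Cut C9–C10 (aldol). Then cut the furan (C7–C11 and O–C12) back to a β-keto ester grown on ring A.
- Enabling feature: C8 and C10 carry oxygen in a 1,3-relationship across the C9 methylene, and the C10 carbonyl is bonded to C1, whose oxygen is the ring A ether. A metal enolate at C8/C9 can therefore be delivered to a chelated C10 ketone, while the furan keeps ring C inert.
- Forward order: ring A (tetrahydrofuran, from (R)-linalool) first. Next the furan, by Roskamp homologation and Feist–Benary condensation on the carbons of the linalool vinyl group (C5, C6). Then ring B by the samarium aldol at C9–C10. Ring C last, by singlet-oxygen oxidation of the furan and dehydration.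
- Stereochemistry: C4 is the carbinol carbon of (R)-linalool. C1 comes from a Shi epoxidation and invertive 5-exo epoxide opening. C10 comes from samarium chelation in the ring closure. C8 comes from a 1,3-syn reduction directed by the C10 hydroxyl. The C5=C6 geometry is fixed by ring B.

Key step: step 11

Remarks: germacrane numbering (C1–C15) is used for all intermediates. The furan α-carbon C12 carries hydrogen (no blocking group); this single α-hydrogen fixes the regiochemistry of the later furan oxidation. The chlorodiol building block is racemic because its stereocentre is oxidised away. Transient centres (C11 in the dihydrofuran, C10 in the Lemieux–Johnson diol, C6 in the hydroxy- and acetoxybutenolides) are carried as epimer mixtures. In the alkylborane the tertiary hydroxyl is drawn free.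

**Route**

Step 1
Reactants: 1 (R)-linalool
Product: 3 cis-furanoid linalool oxide 2-[(2S,5R)-5-ethenyl-5-methyloxolan-2-yl]propan-2-ol (vinyl and hydroxyisopropyl cis), via (3R,6R)-6,7-epoxylinalool 2 (not isolated)
Conditions: D-fructose-derived Shi ketone (cat.), KHSO5 (as 2KHSO5·KHSO4·K2SO4), K2CO3, Bu4NHSO4, MeCN/CH2(OMe)2/aq. borate buffer, 0 °C; crude 2 then CSA (cat.), CH2Cl2, 0 °C; chromatographic removal of the pyranoid isomer
Reagents that add atoms: potassium peroxymonosulfate KHSO5, [K+].[O-]S(=O)(=O)OO
Why: Shi asymmetric epoxidation should oxidise only the electron-rich trisubstituted alkene, on the face that gives the (6R)-epoxide, and acid-catalysed 5-exo opening by the tertiary hydroxyl with inversion at the epoxide CH then sets C1 (S) cis to the vinyl group, while C4 (R) is carried over unchanged from (R)-linalool.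

Step 2
Reactants: 3 cis-furanoid linalool oxide
Product: 5 2-[(2R,5S)-5-(2-hydroxypropan-2-yl)-2-methyloxolan-2-yl]ethan-1-ol, via B-alkyl-9-borabicyclononane 4 (not isolated)
Conditions: 9-BBN, THF, 0 °C to rt; then NaOH, H2O2, H2O, 0 °C
Reagents that add atoms: hydrogen peroxide, OO
Why: Hydroboration–oxidation should place boron on the terminal vinyl carbon (anti-Markovnikov) and alkaline peroxide replaces it by hydroxyl, so C6 becomes a primary carbinol without touching C1 or C4.

Step 3
Reactants: 5 primary/tertiary diol
Product: 6 2-[(2R,5S)-5-(2-hydroxypropan-2-yl)-2-methyloxolan-2-yl]acetaldehyde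
Conditions: TEMPO (cat.), PhI(OAc)2, CH2Cl2, rt
Reagents that add atoms: none
Why: The oxoammonium (TEMPO) oxidation is selective for the primary alcohol, stops at the aldehyde and is close to neutral, so the tertiary alcohol is untouched and β-elimination of the ring A oxygen should not be triggered.

Step 4
Reactants: 6 C6 aldehyde; 7 ethyl diazoacetate
Product: 8 ethyl 4-[(2R,5S)-5-(2-hydroxypropan-2-yl)-2-methyloxolan-2-yl]-3-oxobutanoate
Conditions: SnCl2 (cat.), CH2Cl2, rt
Reagents that add atoms: none
Why: In the Roskamp homologation the diazo carbon adds to the SnCl2-activated aldehyde and a 1,2-hydride shift with loss of nitrogen gives the β-keto ester, which adds C7 and C8.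

Step 5
Reactants: 9 3-chloropropane-1,2-diol (racemic)
Product: 10 1-{[tert-butyl(dimethyl)silyl]oxy}-3-chloropropan-2-ol (racemic)
Conditions: TBSCl, imidazole, CH2Cl2, 0 °C
Reagents that add atoms: tert-butyldimethylsilyl chloride, CC(C)(C)[Si](C)(C)Cl
Why: Silyl ether formation is much faster at the primary than at the secondary hydroxyl, so the monosilyl ether should result.

Step 6
Reactants: 10 silylated chlorohydrin
Product: 11 1-{[tert-butyl(dimethyl)silyl]oxy}-3-chloropropan-2-one
Conditions: Dess–Martin periodinane, CH2Cl2, rt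
Reagents that add atoms: none
Why: Dess–Martin oxidation converts the secondary alcohol into the α-chloro ketone under non-basic conditions that avoid epoxide formation and silyl migration.

Step 7
Reactants: 8 β-keto ester; 11 α-chloro ketone
Product: 13 ethyl 4-{[tert-butyl(dimethyl)silyl]oxymethyl}-2-{[(2R,5S)-5-(2-hydroxypropan-2-yl)-2-methyloxolan-2-yl]methyl}furan-3-carboxylate, via hydroxydihydrofuran 12 (not isolated)
Conditions: pyridine, rt to 50 °C; then TsOH·H2O (cat.), CH2Cl2, 0 °C
Reagents that add atoms: none
Why: In the Feist–Benary furan synthesis the active methylene C7 adds to the ketone carbon of 11 (C7–C11), the enol oxygen displaces chloride (O–C12), and acid-catalysed loss of water aromatises the hydroxydihydrofuran to the 2,3,4-trisubstituted furan with C13 at C11 and hydrogen at C12.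

Step 8
Reactants: 13 furan ester with tertiary alcohol
Product: 14 ethyl 4-{[tert-butyl(dimethyl)silyl]oxymethyl}-2-{[(2R,5S)-2-methyl-5-(prop-1-en-2-yl)oxolan-2-yl]methyl}furan-3-carboxylate
Conditions: Burgess reagent (methyl N-(triethylammoniosulfonyl)carbamate), toluene, 50 °C
Reagents that add atoms: none
Why: Burgess dehydration (syn-elimination through the sulfamate ester) of the tertiary alcohol should take a hydrogen from one of the two methyl groups in preference to the single hindered C1–H on the oxygen-bearing carbon, which gives the isopropenyl group and leaves C1 untouched.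

Step 9
Reactants: 14 isopropenyl furan ester
Product: 15 2-bromo-1-(4-{[tert-butyl(dimethyl)silyl]oxymethyl}-2-{[(2R,5S)-2-methyl-5-(prop-1-en-2-yl)oxolan-2-yl]methyl}furan-3-yl)ethan-1-one
Conditions: CH2Br2, MeLi·LiBr, THF/Et2O, –78 °C; AcOH quench at –78 °C
Reagents that add atoms: dibromomethane, BrCBr
Why: In this halomethyllithium homologation of an ester, LiCH2Br formed in situ by bromine–lithium exchange adds once to the ester, and the tetrahedral lithium alkoxide persists at –78 °C until the cold acidic quench releases the bromomethyl ketone, which installs C9.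

Step 10
Reactants: 15 isopropenyl bromomethyl ketone
Product: 17 1-[(2S,5R)-5-{[3-(2-bromoacetyl)-4-{[tert-butyl(dimethyl)silyl]oxymethyl}furan-2-yl]methyl}-5-methyloxolan-2-yl]ethan-1-one, via vicinal diol 16 (not isolated)
Conditions: OsO4 (cat.), NaIO4, THF/H2O, 0 °C to rt
Reagents that add atoms: osmium tetroxide, O=[Os](=O)(=O)=O (oxygen carrier, regenerated by sodium periodate, [Na+].[O-]I(=O)(=O)=O)
Why: In the Lemieux–Johnson oxidation OsO4 should dihydroxylate the 1,1-disubstituted alkene in preference to the acyl-deactivated furan and periodate cleaves the diol to the C10 methyl ketone, under neutral conditions that should not epimerise C1 or displace the bromide.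

Step 11
Reactants: 17 ring A C10 methyl ketone tethered through C5 to the 3-(bromoacetyl)furan
Product: 19 (1S,4R,10R)-13-{[tert-butyl(dimethyl)silyl]oxy}-10-hydroxy-1,4:6,12-diepoxygermacra-6,11-dien-8-one (furan-masked ring B β-hydroxy ketone), via diiodosamarium enolate 18 (not isolated)
Conditions: SmI2 (2.2 equiv), THF, –78 °C, slow addition of 17 (high dilution); AcOH quench at –78 °C
Reagents that add atoms: none
Why: Two single-electron transfers from divalent samarium cleave the C9–Br bond and give the oxygen-bound trivalent samarium enolate 18, which adds through C9 to the C10 methyl ketone; the closest known reaction type is the SmI2-mediated intramolecular Reformatsky-type aldol of α-bromo carbonyl compounds used to close medium and large rings. Ring B closes by C9–C10 bond formation in a 9-(enolendo)-exo-trig mode when counted through the ring A oxygen (ten-membered when counted through C2 and C3). The new stereocentre C10 is controlled by chelation: the samarium of the enolate binds the C10 carbonyl oxygen and the ring A oxygen and so holds the carbonyl syn to the C1–O bond, and because the tether from C5 can reach C10 only from the ring-oxygen side, C9 should bond to the face that leaves the hydroxyl syn to the ring oxygen and the methyl group outward, which is (10R). The step needs reduction of the α-bromo ketone in preference to the α-alkoxy ketone (no C1–O cleavage) and intramolecular in preference to intermolecular aldol addition; the much faster reduction of the C–Br bond, the absence of a proton source or HMPA, a small excess of SmI2, high dilution and –78 °C should secure both. The chelated tertiary samarium aldolate should resist retro-aldol until it is protonated cold, and C1 is not epimerised because the C10 ketone is consumed without being enolised.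

Step 12
Reactants: 19 β-hydroxy ketone
Product: 21 (1S,4R,8S,10R)-13-{[tert-butyl(dimethyl)silyl]oxy}-1,4:6,12-diepoxygermacra-6,11-diene-8,10-diol (syn-8,10-diol), via diethylboron chelate 20 (not isolated)
Conditions: Et2BOMe, THF/MeOH, –78 °C; NaBH4; pH 7 buffer; MeOH co-evaporation
Reagents that add atoms: none
Why: In the Narasaka–Prasad reduction the boron ties the C10 oxygen and the C8 carbonyl into a six-membered chelate and external hydride should attack C8 on the face that gives the 1,3-syn diol, which sets C8 (S).

Step 13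
Reactants: 21 syn-8,10-diol
Product: 22 (1S,4R,8S,10R)-13-{[tert-butyl(dimethyl)silyl]oxy}-10-hydroxy-1,4:6,12-diepoxygermacra-6,11-dien-8-yl 2-methylprop-2-enoate
Conditions: methacrylic anhydride, Et3N, DMAP (cat.), CH2Cl2, 0 °C
Reagents that add atoms: methacrylic anhydride, C=C(C)C(=O)OC(=O)C(C)=C
Why: DMAP-catalysed acylation esterifies the secondary C8 hydroxyl, whereas the tertiary C10 hydroxyl is too hindered to react under these conditions.

Step 14
Reactants: 22 furan methacrylate
Product: 24 (1S,4R,8S,10R)-13-{[tert-butyl(dimethyl)silyl]oxy}-6,10-dihydroxy-8-(methacryloyloxy)-1,4-epoxygermacr-7(11)-en-12,6-olide (C6 epimers), via furan endoperoxide 23 (not isolated)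
Conditions: O2, hν (visible), tetraphenylporphyrin (cat.), i-Pr2NEt, CH2Cl2, –78 °C to rt
Reagents that add atoms: dioxygen, O=O
Why: Singlet-oxygen [4+2] cycloaddition across the furan α-carbons C6 and C12 followed by base-induced Kornblum–DeLaMare fragmentation of the endoperoxide (removal of its only bridgehead hydrogen, at C12) should give the γ-hydroxybutenolide with the carbonyl at C12 and the hemiketal at C6, the electron-poor methacrylate being inert to singlet oxygen.

Step 15
Reactants: 24 γ-hydroxybutenolide
Product: 26 (1S,4R,5E,8S,10R)-13-{[tert-butyl(dimethyl)silyl]oxy}-10-hydroxy-8-(methacryloyloxy)-1,4-epoxygermacra-5,7(11)-dien-12,6-olide, via 6-acetoxybutenolide 25 (not isolated)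
Conditions: Ac2O, pyridine, DMAP (cat.), CH2Cl2, 0 °C; then DBU, 0 °C
Reagents that add atoms: none
Why: Acetylation of the pseudo-acid hydroxyl and base-promoted 1,2-elimination of acetic acid (C5 being the only carbon that can lose a proton) give the γ-ylidenebutenolide, and ring B allows only the geometry with C4 cis to C7, which is the (E) alkene of the target.

Step 16
Reactants: 26 silyl-protected ylidenebutenolide
Product: 27 (1S,4R,5E,8S,10R)-10,13-dihydroxy-8-(methacryloyloxy)-1,4-epoxygermacra-5,7(11)-dien-12,6-olide
Conditions: HF·pyridine, pyridine/THF, 0 °C to rt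
Reagents that add atoms: none
Why: Fluoride-mediated cleavage of the silyl ether under pyridine-buffered conditions frees the primary C13 hydroxyl without touching the esters or the enol lactone.

Step 17
Reactants: 27 C13 alcohol
Product: 28 CNP0516045.1 (13-acetate)
Conditions: Ac2O, pyridine, CH2Cl2, 0 °C to rt
Reagents that add atoms: acetic anhydride, CC(=O)OC(C)=O
Why: Acetylation of the primary allylic alcohol is fast with Ac2O/pyridine, whereas the tertiary C10 hydroxyl does not react without forcing, so the target should be obtained.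

**Compound list**

1 | (R)-linalool, (3R)-3,7-dimethylocta-1,6-dien-3-ol | CC(C)=CCC[C@](C)(C=C)O | starting material
2 | (3R,6R)-6,7-epoxylinalool, (3R)-5-[(2R)-3,3-dimethyloxiran-2-yl]-3-methylpent-1-en-3-ol | CC1(C)O[C@@H]1CC[C@](C)(C=C)O | intermediate
3 | cis-furanoid linalool oxide, 2-[(2S,5R)-5-ethenyl-5-methyloxolan-2-yl]propan-2-ol | CC(C)(O)[C@@H]1CC[C@](C)(C=C)O1 | intermediate
4 | B-alkyl-9-borabicyclo[3.3.1]nonane from 3 (boron on the terminal vinyl carbon, C6) | CC(C)(O)[C@@H]1CC[C@](C)(CCB2C3CCCC2CCC3)O1 | intermediate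
5 | 2-[(2R,5S)-5-(2-hydroxypropan-2-yl)-2-methyloxolan-2-yl]ethan-1-ol | CC(C)(O)[C@@H]1CC[C@](C)(CCO)O1 | intermediate
6 | 2-[(2R,5S)-5-(2-hydroxypropan-2-yl)-2-methyloxolan-2-yl]acetaldehyde | CC(C)(O)[C@@H]1CC[C@](C)(CC=O)O1 | intermediate
7 | ethyl diazoacetate | CCOC(=O)C=[N+]=[N-] | starting material
8 | ethyl 4-[(2R,5S)-5-(2-hydroxypropan-2-yl)-2-methyloxolan-2-yl]-3-oxobutanoate | CC(C)(O)[C@@H]1CC[C@](C)(CC(=O)CC(=O)OCC)O1 | intermediate
9 | 3-chloropropane-1,2-diol (racemic) | OCC(O)CCl | starting material
10 | 1-{[tert-butyl(dimethyl)silyl]oxy}-3-chloropropan-2-ol (racemic) | CC(C)(C)[Si](C)(C)OCC(O)CCl | intermediate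
11 | 1-{[tert-butyl(dimethyl)silyl]oxy}-3-chloropropan-2-one | CC(C)(C)[Si](C)(C)OCC(=O)CCl | intermediate
12 | ethyl 4-hydroxy-4-(silyloxymethyl)-4,5-dihydrofuran-3-carboxylate carrying the ring A methyl group at C2 of the dihydrofuran (C11 epimers) | CC(C)(O)[C@@H]1CC[C@](C)(CC2=C(C(=O)OCC)C(O)(CO[Si](C)(C)C(C)(C)C)CO2)O1 | intermediate
13 | ethyl 4-{[tert-butyl(dimethyl)silyl]oxymethyl}-2-{[(2R,5S)-5-(2-hydroxypropan-2-yl)-2-methyloxolan-2-yl]methyl}furan-3-carboxylate | CC(C)(O)[C@@H]1CC[C@](C)(Cc2occ(CO[Si](C)(C)C(C)(C)C)c2C(=O)OCC)O1 | intermediate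
14 | ethyl 4-{[tert-butyl(dimethyl)silyl]oxymethyl}-2-{[(2R,5S)-2-methyl-5-(prop-1-en-2-yl)oxolan-2-yl]methyl}furan-3-carboxylate | C=C(C)[C@@H]1CC[C@](C)(Cc2occ(CO[Si](C)(C)C(C)(C)C)c2C(=O)OCC)O1 | intermediate
15 | 2-bromo-1-(4-{[tert-butyl(dimethyl)silyl]oxymethyl}-2-{[(2R,5S)-2-methyl-5-(prop-1-en-2-yl)oxolan-2-yl]methyl}furan-3-yl)ethan-1-one | C=C(C)[C@@H]1CC[C@](C)(Cc2occ(CO[Si](C)(C)C(C)(C)C)c2C(=O)CBr)O1 | intermediate
16 | 1,2-diol from dihydroxylation of the isopropenyl group of 15 (C10 epimers) | CC(O)(CO)[C@@H]1CC[C@](C)(Cc2occ(CO[Si](C)(C)C(C)(C)C)c2C(=O)CBr)O1 | intermediate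
17 | 1-[(2S,5R)-5-{[3-(2-bromoacetyl)-4-{[tert-butyl(dimethyl)silyl]oxymethyl}furan-2-yl]methyl}-5-methyloxolan-2-yl]ethan-1-one (key-step precursor) | CC(=O)[C@@H]1CC[C@](C)(Cc2occ(CO[Si](C)(C)C(C)(C)C)c2C(=O)CBr)O1 | intermediate
18 | diiodosamarium enolate of 17 (O-bound at C8, C8=C9) | CC(=O)[C@@H]1CC[C@](C)(Cc2occ(CO[Si](C)(C)C(C)(C)C)c2C(=C)O[Sm](I)I)O1 | intermediate
19 | (1S,4R,10R)-13-{[tert-butyl(dimethyl)silyl]oxy}-10-hydroxy-1,4:6,12-diepoxygermacra-6,11-dien-8-one (key-step product) | O=C1C[C@@](C)(O)[C@@H]2CC[C@](C)(Cc3occ(CO[Si](C)(C)C(C)(C)C)c31)O2 | intermediate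
20 | C10 O-diethylborinate of 19 (boron chelated to the C8 carbonyl) | O=C1C[C@@](C)(OB(CC)CC)[C@@H]2CC[C@](C)(Cc3occ(CO[Si](C)(C)C(C)(C)C)c31)O2 | intermediate
21 | (1S,4R,8S,10R)-13-{[tert-butyl(dimethyl)silyl]oxy}-1,4:6,12-diepoxygermacra-6,11-diene-8,10-diol | O[C@H]1C[C@@](C)(O)[C@@H]2CC[C@](C)(Cc3occ(CO[Si](C)(C)C(C)(C)C)c31)O2 | intermediate
22 | 8-O-methacrylate of 21 | C=C(C)C(=O)O[C@H]1C[C@@](C)(O)[C@@H]2CC[C@](C)(Cc3occ(CO[Si](C)(C)C(C)(C)C)c31)O2 | intermediate
23 | 6,12-endoperoxide of furan 22 | C=C(C)C(=O)O[C@H]1C[C@@](C)(O)[C@@H]2CC[C@](C)(CC34OOC(O3)C(CO[Si](C)(C)C(C)(C)C)=C41)O2 | intermediate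
24 | (1S,4R,8S,10R)-13-silyloxy-6,10-dihydroxy-8-(methacryloyloxy)-1,4-epoxygermacr-7(11)-en-12,6-olide (C6 epimers) | C=C(C)C(=O)O[C@H]1C[C@@](C)(O)[C@@H]2CC[C@](C)(CC3(O)OC(=O)C(CO[Si](C)(C)C(C)(C)C)=C31)O2 | intermediate
25 | 6-O-acetate of 24 (C6 epimers) | C=C(C)C(=O)O[C@H]1C[C@@](C)(O)[C@@H]2CC[C@](C)(CC3(OC(C)=O)OC(=O)C(CO[Si](C)(C)C(C)(C)C)=C31)O2 | intermediate
26 | (1S,4R,5E,8S,10R)-13-{[tert-butyl(dimethyl)silyl]oxy}-10-hydroxy-8-(methacryloyloxy)-1,4-epoxygermacra-5,7(11)-dien-12,6-olide | C=C(C)C(=O)O[C@H]1C[C@@](C)(O)[C@@H]2CC[C@](C)(/C=C3/OC(=O)C(CO[Si](C)(C)C(C)(C)C)=C31)O2 | intermediate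
27 | (1S,4R,5E,8S,10R)-10,13-dihydroxy-8-(methacryloyloxy)-1,4-epoxygermacra-5,7(11)-dien-12,6-olide | C=C(C)C(=O)O[C@H]1C[C@@](C)(O)[C@@H]2CC[C@](C)(/C=C3/OC(=O)C(CO)=C31)O2 | intermediate
28 | CNP0516045.1, (1S,4R,5E,8S,10R)-13-acetoxy-10-hydroxy-8-(methacryloyloxy)-1,4-epoxygermacra-5,7(11)-dien-12,6-olide | C=C(C)C(=O)O[C@H]1C[C@@](C)(O)[C@@H]2CC[C@](C)(/C=C3/OC(=O)C(COC(C)=O)=C31)O2 | target

**Step count and risks**

Total step count: 17. Longest linear sequence: 15 steps (steps 1–4 and 7–17 from (R)-linalool); steps 5 and 6 make the chloro ketone in a side branch.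

Steps most likely to fail:

1. Step 11. The samarium enolate may be protonated, or may add intermolecularly, faster than the strained medium ring closes. The ketone may also react through its non-chelated rotamer, which would set C10 with the wrong configuration. The fallback sets out from 17 and keeps the C9–C10 disconnection but separates enolate formation from ring closure. Zinc and Me3SiCl should convert the α-bromo ketone regiospecifically into the trimethylsilyl enol ether F1. F1 is then closed under high dilution with TiCl4 in CH2Cl2 at –78 °C in an intramolecular Mukaiyama aldol addition. Titanium chelation between the C10 carbonyl and the ring A oxygen directs the same face. Aqueous work-up returns to the route at 19.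

2. Step 12. Hydride delivery to C8 inside the medium ring may show poor facial selectivity, or may favour the anti diol, because the boron chelate is conformationally constrained by ring B. The fallback sets out from 19 and uses internal hydride delivery instead. Me4NBH(OAc)3 in MeCN/AcOH (Evans–Saksena reduction) should give the anti diol, (1S,4R,8R,10R)-diol F2. A Mitsunobu esterification with methacrylic acid, PPh3 and diisopropyl azodicarboxylate then inverts C8 while installing the ester. This comes back to the route at 22.

3. Step 9. Addition of the short-lived carbenoid to the flanked, vinylogous-carbonate ester may be too slow. Carbenoid decomposition, double addition or deprotonation at C5 would then take over. The fallback sets out from 14 and builds the bromomethyl ketone through a diazo ketone. KOSiMe3 in THF cleaves the ester to the furan-3-carboxylic acid F3. 1-Chloro-N,N,2-trimethylprop-1-en-1-amine converts it under neutral conditions into the acid chloride F4. Excess diazomethane gives the diazomethyl ketone F5. HBr in Et2O at –20 °C then replaces nitrogen by bromide, which comes back to the route at 15.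

Further compounds
F1 | step 11 | trimethylsilyl enol ether of 17 (C8=C9, O–SiMe3 at C8) | CC(=O)[C@@H]1CC[C@](C)(Cc2occ(CO[Si](C)(C)C(C)(C)C)c2C(=C)O[Si](C)(C)C)O1
F2 | step 12 | (1S,4R,8R,10R)-13-{[tert-butyl(dimethyl)silyl]oxy}-1,4:6,12-diepoxygermacra-6,11-diene-8,10-diol (anti diol) | O[C@@H]1C[C@@](C)(O)[C@@H]2CC[C@](C)(Cc3occ(CO[Si](C)(C)C(C)(C)C)c31)O2
F3 | step 9 | 4-{[tert-butyl(dimethyl)silyl]oxymethyl}-2-{[(2R,5S)-2-methyl-5-(prop-1-en-2-yl)oxolan-2-yl]methyl}furan-3-carboxylic acid | C=C(C)[C@@H]1CC[C@](C)(Cc2occ(CO[Si](C)(C)C(C)(C)C)c2C(=O)O)O1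
F4 | step 9 | acid chloride of F3 | C=C(C)[C@@H]1CC[C@](C)(Cc2occ(CO[Si](C)(C)C(C)(C)C)c2C(=O)Cl)O1
F5 | step 9 | diazomethyl ketone from F4 | C=C(C)[C@@H]1CC[C@](C)(Cc2occ(CO[Si](C)(C)C(C)(C)C)c2C(=O)C=[N+]=[N-])O1
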